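All runs come from a simulation from invented constants; scatter was added.

| setting | beta | delta | zeta | autumn | dawn | noon | dusk |
|---|---|---|---|---|---|---|---|
| starting material | 0.050 M | 0.050 M | 0.050 M | 0.050 M | 0.050 M (fed, over 2.5 h) | 0.050 M | 0.050 M (in portions, 3, over 2.5 h) |
| reagent | 0.25 M | 0.25 M | 0.25 M | 0.250 M | 0.250 M | 0.250 M (fed, over 2.5 h) | 0.250 M |
| protic impurity | 0.050 M | 0.050 M | 0.050 M | 0.0500 M | 0.0500 M | 0.0500 M | 0.0500 M |
| free catalyst | 0.36 mM | 0.24 mM | 0.54 mM | 0.36 mM | 0.36 mM | 0.36 mM | 0.36 mM |
| remark | run made earlier | run made earlier | run made earlier | everything together at the start | all else is in the flask from the start; the feed brings no volume worth counting | all else is in the flask from the start; the feed brings no volume worth counting | first portion at the start, last at 2.5 h |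
| time |  |  |  | 12 h | 12 h | 12 h | 12 h |

- beta (time / h: product / %, starting material / %): 1.00: 80.0, 13.5; 1.33: 84.8, 7.7; 2.00: 89.5, 3.9; 3.00: 91.9, 1.5; 5.00: 93.0, 0.4; 8.00: 93.2, 0; 12.0: 91.9, 0
- delta (time / h: product / %, starting material / %): 1.00: 67.3, 24.2; 1.33: 74.7, 17.1; 2.00: 82.1, 8.3; 3.00: 85.4, 4.6; 5.00: 88.9, 1.5; 8.00: 88.3, 0.3; 12.0: 88.5, 0.4
- zeta (time / h: product / %, starting material / %): 1.00: 88.8, 5.8; 1.33: 92.0, 2.7; 2.00: 94.4, 0.9; 3.00: 95.0, 0.2; 5.00: 95.1, 0; 8.00: 95.9, 0.4; 12.0: 94.5, 0

(scatter of a reading: 0.5 percentage points)

- the flask that comes out highest in amount of product, in percent of the starting material charged, or "all alike" when all lie within 1.5 percentage points (autumn / dawn / noon / dusk / all alike)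
- product at the end, in percent of the starting material charged, autumn
- product at the end, in percent of the starting material charged, dawn
- product at the end, in percent of the starting material charged, noon
- product at the end, in percent of the starting material charged, dusk

- Time was what I read first, for you taking over this bench. The pseudo-first-order plot of starting material in the delta run bends with the clock, so I took c(free catalyst) to be decaying at one steady rate. Its readings at 1.00 h and 2.00 h gave a decay constant of 0.282 h⁻¹, so a catalyst half-life of 2.46 h.
- I then multiplied the product missing at 12.0 h by the catalyst charge. This gave 0.0276 mM for delta, 0.0292 mM for beta and 0.0297 mM for zeta. I called their mean, 0.0288 mM, the loss number: the share lost times the c(free catalyst) that the starting material meets on arrival.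
- Autumn has everything in at the start, so I expected 92.0% product there.
- In dawn, the mean portion of starting material arrives at 1.25 h, about half of a catalyst half-life. It meets 0.253 mM, so I expected 88.6%, less than autumn. My advice was not to feed the starting material.
- The beta, delta and zeta runs each held reagent at 0.25 M, so I made no reckoning for noon.
- The forecast named dawn as highest and gave autumn 93%, dawn 94.7%, dusk 93.3% and noon 78%, with “the feed keeps starting material low”. My dawn lay below its range.
- The flasks gave autumn 92.4%, dawn 88.8%, dusk 88.5% and noon 79.5%, so autumn came out highest.

    free catalyst → spent catalyst (k = 0.260 h⁻¹)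
    starting material + protic impurity → quenched substrate (k = 3.05 M⁻¹ h⁻¹)
    starting material + reagent + free catalyst → free catalyst + product (k = 25600 M⁻² h⁻¹)

- Noon's own loss number, its lost share times its catalyst charge, was 0.0738 mM, more than the 0.0288 mM of the runs. The neighbouring flask is noon with free catalyst cut to 0.220 mM. Holding noon's number there, I reckoned a loss of 33.5% and so 66.5% product. The neighbour gave 72.7%, higher than reckoned, with 0.91% of its charged starting material left after 12.0 h.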